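**Strategy.** Each resorcinol ring is numbered C1 (bridge carbon), C2 (OH), C4 (OMe), C6 (arylethyl arm). The plan cuts C1–C6 and C2–C3 in both rings, so that C2–C1–CH2–C1′–C2′ is a methylene-linked bis-malonate and C3–C6 of each ring is a methyl enone with the arm on its β-carbon. One two-directional Michael–Claisen annulation joins tetraallyl propane-1,1,3,3-tetracarboxylate with two molecules of (E)-6-(4-benzyloxy-3-methoxyphenyl)hex-3-en-2-one and closes both carbocycles as cyclohexane-1,3-diones with the bridge fixed at C1. Allyl esters are chosen so that the C1 ester first steers enol-ether formation to C4 and then leaves under neutral palladium catalysis.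

Key step: step 5

Remark: the target has no stereocentre and no stereogenic double bond, so no enantiomer has to be selected; compounds 9–13 are diastereomer mixtures whose sp3 centres are erased on aromatisation.

Remark (design): the ester groups of the tetracarboxylate are spectators of the annulation. Allyl replaces ethyl because a quaternary ethyl ester at C1 could only be removed with hot alkali, which would rule out forming the enol ether while C1 still shields C2.

Step 1
Reactants: 1 3-(4-hydroxy-3-methoxyphenyl)propanoic acid (dihydroferulic acid)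
Product: 2 benzyl 3-[4-(benzyloxy)-3-methoxyphenyl]propanoate
Conditions: BnBr (2.3 equiv), K2CO3 (3 equiv), DMF, 60 °C
Reagents that add atoms: benzyl bromide, BrCc1ccccc1
Why: Williamson etherification of the phenoxide and SN2 alkylation of the carboxylate by the same halide should give the benzyl ether and benzyl ester in one operation.

Step 2
Reactants: 2 benzyl 3-[4-(benzyloxy)-3-methoxyphenyl]propanoate
Product: 3 3-[4-(benzyloxy)-3-methoxyphenyl]propanal
Conditions: DIBAL-H (1.1 equiv), CH2Cl2, −78 °C; MeOH, then aq. Rochelle salt
Reagents that add atoms: none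
Why: Partial ester reduction with DIBAL-H should stop at the aluminium hemiacetal at −78 °C, which releases the aldehyde only on work-up, while the aryl benzyl ether is inert to the hydride.

Step 3
Reactants: 3 3-[4-(benzyloxy)-3-methoxyphenyl]propanal; 4 1-(triphenylphosphoranylidene)propan-2-one (1.2 equiv)
Product: 5 (E)-6-[4-(benzyloxy)-3-methoxyphenyl]hex-3-en-2-one
Conditions: toluene, 80 °C
Reagents that add atoms: 1-(triphenylphosphoranylidene)propan-2-one (compound 4), CC(=O)C=P(c1ccccc1)(c1ccccc1)c1ccccc1
Why: Wittig olefination of an unbranched aldehyde with a stabilised acyl ylide should deliver the E-enone under thermodynamic control of the oxaphosphetane.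

Step 4
Reactants: 6 diallyl malonate (2.1 equiv); 7 formaldehyde (37% aq.)
Product: 8 tetraallyl propane-1,1,3,3-tetracarboxylate
Conditions: Et2NH (cat.), neat, 0 °C → rt, then 90 °C
Reagents that add atoms: formaldehyde (compound 7), C=O
Why: Knoevenagel condensation gives the methylenemalonate, which takes up a second malonate by Michael addition, the classical entry to propane-1,1,3,3-tetracarboxylates.

Step 5
Reactants: 8 tetraallyl propane-1,1,3,3-tetracarboxylate (1 equiv); 5 (E)-6-[4-(benzyloxy)-3-methoxyphenyl]hex-3-en-2-one (2.3 equiv)
Product: 10 diallyl 1,1′-methylenebis{6-[2-(4-(benzyloxy)-3-methoxyphenyl)ethyl]-2,4-dioxocyclohexane-1-carboxylate} (diastereomer mixture), via acyclic bis-Michael adduct 9 (not isolated)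
Conditions: NaH (2.4 equiv) in allyl alcohol–THF (gives NaOCH2CH=CH2), 8, 0 °C; then 5, rt; then 70 °C; cold 1 M HCl
Reagents that add atoms: none
Why: The alkoxide turns both tertiary malonate C–H groups of 8 into stabilised carbanions, each adds in conjugate fashion to the β-carbon of 5 (C1–C6), and the methyl ketone enolate of each adduct then attacks one of the two geminal allyl esters (C2–C3) and expels allyloxide. The closest known reaction type is the malonate–enone Michael addition followed by Claisen (Dieckmann-type) cyclisation that underlies the classical 5-alkylresorcinol synthesis, here run twice on a 2-substituted malonate. Each ring closes in a 6-(enolexo)-exo-trig mode, the alternatives (a four-membered ring from the C5 enolate, an eight-membered ring onto the distal malonate) being uncompetitive. The four sp3 centres formed (C1, C6, C1′, C6′) arise without control and need none, since all are erased in steps 7 and 8. The step needs 1,4- over 1,2-addition, which the soft, reversibly adding malonate anion secures, and it needs the bis-malonate to survive without retro-Michael loss of methylenemalonate, which is secured by deprotonating both malonate carbons before the enone is admitted (a dianion cannot expel a second carbanion), by the matched allyloxide that makes ester exchange degenerate, and by the final formation of two acidic β-diketone enolates. Because the CH2 bridge sits on the malonate carbon before either ring exists, it can only end up on C1.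

Step 6
Reactants: 10 diallyl 1,1′-methylenebis{6-[2-(4-(benzyloxy)-3-methoxyphenyl)ethyl]-2,4-dioxocyclohexane-1-carboxylate}
Product: 11 diallyl 1,1′-methylenebis{6-[2-(4-(benzyloxy)-3-methoxyphenyl)ethyl]-4-methoxy-2-oxocyclohex-3-ene-1-carboxylate}
Conditions: MeOH, TsOH·H2O (10 mol %), 3 Å MS, rt
Reagents that add atoms: methanol, CO
Why: Acid-catalysed enol etherification (a vinylogous Fischer esterification) should occur by methanol addition to the protonated C4 carbonyl, which lies between two CH2 groups, whereas C2 is screened by the fully substituted C1, and the hindered allyl ester should not exchange at room temperature.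

Step 7
Reactants: 11 diallyl 1,1′-methylenebis{6-[2-(4-(benzyloxy)-3-methoxyphenyl)ethyl]-4-methoxy-2-oxocyclohex-3-ene-1-carboxylate}
Product: 12 6,6′-methylenebis{5-[2-(4-(benzyloxy)-3-methoxyphenyl)ethyl]-3-methoxycyclohex-2-en-1-one}
Conditions: Pd(OAc)2 (5 mol %), PPh3 (20 mol %), HCO2H (5 equiv), Et3N (6 equiv), THF, rt → 40 °C
Reagents that add atoms: none
Why: In this Tsuji deallylative decarboxylation Pd(0) ionises each allyl β-keto ester, the carboxylate loses CO2 to a palladium dienolate and formate supplies the hydrogen for C1 and for propene, a process that is insensitive to the steric shielding of the ester and leaves enol ethers and benzyl ethers untouched.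

Step 8
Reactants: 12 6,6′-methylenebis{5-[2-(4-(benzyloxy)-3-methoxyphenyl)ethyl]-3-methoxycyclohex-2-en-1-one}
Product: 14 2,2′-methylenebis{3-[2-(4-(benzyloxy)-3-methoxyphenyl)ethyl]-5-methoxyphenol}, via bis(trimethylsilyl dienol ether) 13 (not isolated)
Conditions: TMSCl (6 equiv), LDA (2.6 equiv), THF, −78 °C (in situ quench); then Pd(OAc)2 (2.2 equiv), MeCN, rt; dil. HCl work-up
Reagents that add atoms: chlorotrimethylsilane, C[Si](C)(C)Cl (silicon is carried only in intermediate 13)
Why: In this Saegusa–Ito oxidation, kinetic α′-deprotonation of each vinylogous ester at C1 (the Stork–Danheiser site) and O-silylation give the 2-silyloxy-1,3-dienes, Pd(II) forms the C1 palladium enolate, and β-hydride elimination gives a cyclohexadienone that should tautomerise to the phenol, so that OH lands on C2 and OMe stays on C4.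

Step 9
Reactants: 14 2,2′-methylenebis{3-[2-(4-(benzyloxy)-3-methoxyphenyl)ethyl]-5-methoxyphenol}
Product: 15 2,2′-methylenebis{3-[2-(4-hydroxy-3-methoxyphenyl)ethyl]-5-methoxyphenol} (CNP0078998.0)
Conditions: H2 (1 atm), 10% Pd/C, EtOAc–MeOH, rt
Reagents that add atoms: none
Why: Catalytic hydrogenolysis should cleave the two aryl benzyl ethers cleanly, since the molecule holds no other reducible group.

**Compound list**

1 | 3-(4-hydroxy-3-methoxyphenyl)propanoic acid (dihydroferulic acid) | COc1cc(CCC(=O)O)ccc1O | starting material
2 | benzyl 3-[4-(benzyloxy)-3-methoxyphenyl]propanoate | COc1cc(CCC(=O)OCc2ccccc2)ccc1OCc1ccccc1 | intermediate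
3 | 3-[4-(benzyloxy)-3-methoxyphenyl]propanal | COc1cc(CCC=O)ccc1OCc1ccccc1 | intermediate
4 | 1-(triphenylphosphoranylidene)propan-2-one | CC(=O)C=P(c1ccccc1)(c1ccccc1)c1ccccc1 | starting material
5 | (E)-6-[4-(benzyloxy)-3-methoxyphenyl]hex-3-en-2-one | CC(=O)/C=C/CCc1ccc(OCc2ccccc2)c(OC)c1 | intermediate
6 | diallyl malonate | C=CCOC(=O)CC(=O)OCC=C | starting material
7 | formaldehyde | C=O | starting material
8 | tetraallyl propane-1,1,3,3-tetracarboxylate | C=CCOC(=O)C(CC(C(=O)OCC=C)C(=O)OCC=C)C(=O)OCC=C | intermediate
9 | tetraallyl 4,8-bis{2-[4-(benzyloxy)-3-methoxyphenyl]ethyl}-2,10-dioxoundecane-5,5,7,7-tetracarboxylate (acyclic bis-Michael adduct, diastereomer mixture; the two Michael and two Claisen events may interleave) | CC(=O)CC(CCc1ccc(OCc2ccccc2)c(OC)c1)C(C(=O)OCC=C)(C(=O)OCC=C)CC(C(=O)OCC=C)(C(=O)OCC=C)C(CCc1ccc(OCc2ccccc2)c(OC)c1)CC(C)=O | intermediate (not isolated)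
10 | diallyl 1,1′-methylenebis{6-[2-(4-(benzyloxy)-3-methoxyphenyl)ethyl]-2,4-dioxocyclohexane-1-carboxylate} (diastereomer mixture) | C=CCOC(=O)C1(CC2(C(=O)OCC=C)C(=O)CC(=O)CC2CCc2ccc(OCc3ccccc3)c(OC)c2)C(=O)CC(=O)CC1CCc1ccc(OCc2ccccc2)c(OC)c1 | intermediate
11 | diallyl 1,1′-methylenebis{6-[2-(4-(benzyloxy)-3-methoxyphenyl)ethyl]-4-methoxy-2-oxocyclohex-3-ene-1-carboxylate} (diastereomer mixture) | C=CCOC(=O)C1(CC2(C(=O)OCC=C)C(=O)C=C(OC)CC2CCc2ccc(OCc3ccccc3)c(OC)c2)C(=O)C=C(OC)CC1CCc1ccc(OCc2ccccc2)c(OC)c1 | intermediate
12 | 6,6′-methylenebis{5-[2-(4-(benzyloxy)-3-methoxyphenyl)ethyl]-3-methoxycyclohex-2-en-1-one} (diastereomer mixture) | COC1=CC(=O)C(CC2C(=O)C=C(OC)CC2CCc2ccc(OCc3ccccc3)c(OC)c2)C(CCc2ccc(OCc3ccccc3)c(OC)c2)C1 | intermediate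
13 | 2,2′-methylenebis{3-[2-(4-(benzyloxy)-3-methoxyphenyl)ethyl]-5-methoxy-1-[(trimethylsilyl)oxy]cyclohexa-1,5-diene} (diastereomer mixture) | COC1=CC(O[Si](C)(C)C)=C(CC2=C(O[Si](C)(C)C)C=C(OC)CC2CCc2ccc(OCc3ccccc3)c(OC)c2)C(CCc2ccc(OCc3ccccc3)c(OC)c2)C1 | intermediate (not isolated)
14 | 2,2′-methylenebis{3-[2-(4-(benzyloxy)-3-methoxyphenyl)ethyl]-5-methoxyphenol} | COc1cc(O)c(Cc2c(O)cc(OC)cc2CCc2ccc(OCc3ccccc3)c(OC)c2)c(CCc2ccc(OCc3ccccc3)c(OC)c2)c1 | intermediate
15 | 2,2′-methylenebis{3-[2-(4-hydroxy-3-methoxyphenyl)ethyl]-5-methoxyphenol} (CNP0078998.0, achiral) | COc1cc(O)c(Cc2c(O)cc(OC)cc2CCc2ccc(O)c(OC)c2)c(CCc2ccc(O)c(OC)c2)c1 | target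

**Step count and risks**

Total step count: 9. Longest linear sequence: 8 (steps 1–3 and 5–9 from dihydroferulic acid; step 4 is a one-step side branch).

Steps most likely to fail:

1. Step 5. The hindered tertiary carbanions may add too slowly, so that the enone self-condenses. The bis-malonate may leak by retro-Michael fragmentation once only one of its carbons is deprotonated. The second annulation may stall after the first ring has formed. The fallback sets out from 8 (with 5) and returns at 9. Compound 8 would be O-silylated (TMSOTf, Et3N, CH2Cl2, 0 °C) to diallyl 2,4-bis[(allyloxy)(trimethylsilyloxy)methylidene]pentanedioate F1. A TiCl4-promoted Mukaiyama–Michael addition of F1 to 5 (CH2Cl2, −78 °C) should then give 9 as an isolable compound, with no free malonate anion ever present. Kinetic deprotonation of the two methyl ketones of 9 (LiHMDS, THF, −78 → 0 °C) would effect the double Claisen closure in a separate operation and rejoin the route at 10.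

2. Step 8. Deprotonation of the congested tertiary C1–H may be incomplete or give way to γ-deprotonation. The silyl dienol ether may be protodesilylated back to 12. Only one of the two rings may be oxidised. The fallback sets out from 12 and returns at 15. Heating 12 with 10% Pd/C in mesitylene at 160 °C under argon should dehydrogenate both rings heterogeneously, with the two benzyl ethers acting as internal hydrogen acceptors (transfer hydrogenolysis). Brief stirring under H2 at rt would then complete the debenzylation. This bypasses 13 and 14, and no compound outside the list is made (F0).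

3. Step 6. The non-enolisable β-keto ester may be opened by acid-induced methanolysis (retro-Claisen) or may exchange its allyl group, or etherification next to the quaternary centre may be too slow. The fallback sets out from 10 and returns at 12 by inverting the order. Deallylative decarboxylation of 10 (Pd(OAc)2, PPh3, HCO2H, Et3N, THF) would give 4,4′-methylenebis{5-[2-(4-(benzyloxy)-3-methoxyphenyl)ethyl]cyclohexane-1,3-dione} F2. Etherification of F2 (MeOH, TsOH) would then rely on the smaller steric bias of the tertiary C1 and the neighbouring arm to place OMe on C4.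

**Further compounds**

F1 | step 5 | diallyl 2,4-bis[(allyloxy)(trimethylsilyloxy)methylidene]pentanedioate | C=CCOC(=O)C(CC(C(=O)OCC=C)=C(OCC=C)O[Si](C)(C)C)=C(OCC=C)O[Si](C)(C)C
F2 | step 6 | 4,4′-methylenebis{5-[2-(4-(benzyloxy)-3-methoxyphenyl)ethyl]cyclohexane-1,3-dione} | O=C1CC(=O)C(CC2C(=O)CC(=O)CC2CCc2ccc(OCc3ccccc3)c(OC)c2)C(CCc2ccc(OCc3ccccc3)c(OC)c2)C1
F0 | step 8 | none | none
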